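A direct plan would close ring B in one intermolecular [3+2] event (benzofuran numbering; ring A = benzo ring, ring B = dihydrofuran ring, ring C = dimethoxyphenyl ring): a nitrocatechol cinnamate would be reduced to the aminocatechol A1 and diazotised to the acetoxy quinone diazide A2, whose chiral dirhodium carbenoid would add to (E)-3-(3,4-dimethoxyphenyl)allyl acetate A3 to give the diacetate A4, and saponification would finish.
Its weakest step would be the carbenoid cycloaddition, which would have to form C3–C3a, O1–C2 and both stereocentres at once in a reaction type without precedent for a monocyclic quinone diazide, for a 1,2-disubstituted styrene or in asymmetric form.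
That ring closure would run through an open benzylic zwitterion, so C2 and in the end the ee would be left to chance and to recrystallisation, and the step would spend both fragments at the point of convergence.
The second weak step would be the diazotisation of A1 to A2: with the reduction before it, three operations would move one nitrogen atom through three oxidation levels without any gain in skeleton and would end in a light- and heat-sensitive diazo ketone.
The third would be the nitro reduction to A1 itself, since this electron-rich aminocatechol oxidises in air and would have to be used crude.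

Plan of the new route
The retrosynthesis cuts the C2–C3 bond between the two stereocentres first (carbenoid C–H insertion), then C3–C3a (aryl iodide/diazoacetate coupling) and O1–CH2 (Williamson ether); the C(α)=C(β) bond of the acrylic acid (Doebner) and the CH2OH group (ester reduction) are left for the end.
The feature used is that C2 carries a hydrogen that is benzylic to the electron-rich ring C, α to O1 and 1,5 to C3, while C3 is flanked by ring A (donor) and by the carbon of the later CH2OH group, carried as an ester (acceptor): a donor/acceptor carbenoid at C3 faces a doubly activated C–H bond at C2.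
Rings A and C are bought and joined first through O1 as an open aryl benzyl ether; ring B then closes last, at carbon and not at oxygen, from a precursor without any stereocentre.
C2 would be set by the catalyst in a well-precedented intramolecular five-ring closure and C3 by thermodynamics (cis and trans esters converge on trans), so no centre and no ring closure is left to chance.
No nitro, amino or quinone diazide stage arises: the only diazo compound is a stabilised aryldiazoacetate made in one step at a C–I bond, and no intermolecular cycloaddition is needed.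
Key step: step 4

Assumption: Rh2(S-PTTL)4 is taken to select the benzylic hydrogen that leads to the (2R) centre; should the sense of induction on this substrate be the opposite, its mirror image Rh2(R-PTTL)4 would be used with no other change.

Step 1
Reactants: 1 5-iodovanillin (4-hydroxy-3-iodo-5-methoxybenzaldehyde)
Product: 2 3,4-dihydroxy-5-iodobenzaldehyde
Conditions: AlCl3 (1.1 equiv), pyridine (4.4 equiv), CH2Cl2, reflux, 24 h; then 2 M HCl
Reagents that add atoms: none
Why: Chelation-assisted ether cleavage (aluminium chloride–pyridine demethylation of an o-hydroxyaryl methyl ether): the aluminium phenoxide formed at the free OH binds the neighbouring methoxy oxygen, so only this methyl group is handed to the nucleophile, and the iodide and the aldehyde are left alone.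

Step 2
Reactants: 2 3,4-dihydroxy-5-iodobenzaldehyde; 3 3,4-dimethoxybenzyl chloride
Product: 5 2-[(3,4-dimethoxyphenyl)methoxy]-5-formyl-3-iodophenyl acetate, via monobenzyl ether 4 (not isolated)
Conditions: 3 (1.05 equiv), Li2CO3 (1.5 equiv), NaI (0.1 equiv), DMF, 45 °C, N2; then Et3N (2.5 equiv), Ac2O (1.5 equiv), DMAP (5 mol %), 0 °C to rt
Reagents that add atoms: acetic anhydride CC(=O)OC(C)=O
Why: Williamson ether synthesis under acidity control followed by O-acetylation: the 4-OH, para to the formyl group and ortho to iodine, is the more acidic phenol, so the weak base forms only its phenoxide and ring C goes on the oxygen that becomes O1 (the selectivity relied on for 4-O-alkylation of 5-substituted 3,4-dihydroxybenzaldehydes), and the acetate then caps the later O7 so that no O–H bond meets the carbenoid.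

Step 3
Reactants: 5 2-[(3,4-dimethoxyphenyl)methoxy]-5-formyl-3-iodophenyl acetate; 6 ethyl diazoacetate
Product: 7 ethyl 2-{3-acetoxy-2-[(3,4-dimethoxyphenyl)methoxy]-5-formylphenyl}-2-diazoacetate
Conditions: 6 (1.5 equiv), Pd(PPh3)4 (5 mol %), Ag2CO3 (0.5 equiv), Et3N (1.3 equiv), toluene, rt, dark
Reagents that add atoms: none
Why: Palladium-catalysed cross-coupling of an aryl iodide with ethyl diazoacetate with retention of the diazo group: oxidative addition of the C–I bond to zerovalent palladium, transfer of the C-metallated diazoacetate formed from 6 with base and silver carbonate, and C–C reductive elimination should give the donor/acceptor aryldiazoacetate directly, under neutral room-temperature conditions that leave the acetate and the aldehyde alone.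

Step 4
Reactants: 7 ethyl 2-{3-acetoxy-2-[(3,4-dimethoxyphenyl)methoxy]-5-formylphenyl}-2-diazoacetate
Product: 9 ethyl (2R,3S)-7-acetoxy-2-(3,4-dimethoxyphenyl)-5-formyl-2,3-dihydro-1-benzofuran-3-carboxylate (cis), via rhodium carbenoid 8 (not isolated)
Conditions: Rh2(S-PTTL)4 (dirhodium tetrakis[N-phthaloyl-(S)-tert-leucinate], 2 mol %), 4 Å MS, toluene, −60 °C, 7 added over 2 h, then to −40 °C
Reagents that add atoms: none
Why: Rh2(S-PTTL)4 takes N2 from 7 and gives the donor/acceptor carbenoid 8 (ring A as donor, the ester as acceptor), whose electrophilic carbon, the later C3, inserts into one of the two enantiotopic C–H bonds of the O1–CH2 group through a three-centre, hydride-transfer-like transition state, so that the C2–C3 bond forms and the catalyst is released. The closest known reaction type is the enantioselective intramolecular 1,5 C–H insertion of ortho-benzyloxy aryldiazoacetates with phthalimido-tert-leucinate dirhodium catalysts, which gives cis-2-aryl-2,3-dihydrobenzofuran-3-carboxylates. Ring B closes in this step as a five-membered ring by 1,5-insertion, with O1 and the C3a–C7a edge of ring A as the tether. C2 is set by the chiral carboxylate pocket of the catalyst, which chooses between the two benzylic hydrogens, and C3 arises cis to the aryl group under kinetic control of the concerted insertion and is corrected in step 5, so that only C2 has to be right here. The step needs chemoselectivity for this C–H bond over attack of the carbenoid on ring C, on the formyl oxygen or on an O–H bond; it is secured by the double activation of the C2–H bond (benzylic to a 4-methoxyaryl ring and α to oxygen) and its 1,5 position, by low temperature and slow addition, and by the acetate on O7.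

Step 5
Reactants: 9 ethyl (2R,3S)-7-acetoxy-2-(3,4-dimethoxyphenyl)-5-formyl-2,3-dihydro-1-benzofuran-3-carboxylate
Product: 10 ethyl (2R,3R)-2-(3,4-dimethoxyphenyl)-5-formyl-7-hydroxy-2,3-dihydro-1-benzofuran-3-carboxylate (trans)
Conditions: NaOEt (1.5 equiv), EtOH/THF, 0 °C to rt, N2; then AcOH; recrystallise if the ee needs raising
Reagents that add atoms: none
Why: Base-mediated epimerisation under thermodynamic control joined to transesterification of the aryl acetate: ethoxide reversibly removes the C3 hydrogen, the only acidic C–H, and reprotonation funnels the cis ester (and any trans ester already present) into the more stable trans ester, so C3 inverts from S to R while C2, which has no acidic hydrogen, keeps its configuration, and the same ethoxide frees O7 and matches the ethyl ester.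

Step 6
Reactants: 10 ethyl (2R,3R)-2-(3,4-dimethoxyphenyl)-5-formyl-7-hydroxy-2,3-dihydro-1-benzofuran-3-carboxylate; 11 malonic acid
Product: 13 (E)-3-[(2R,3R)-2-(3,4-dimethoxyphenyl)-3-(ethoxycarbonyl)-7-hydroxy-2,3-dihydro-1-benzofuran-5-yl]prop-2-enoic acid, via arylidenemalonic acid 12 (not isolated)
Conditions: 11 (3 equiv), piperidine (0.2 equiv), pyridine, 85 °C, N2; then 1 M HCl, 0 °C, to pH 3
Reagents that add atoms: none
Why: Knoevenagel–Doebner condensation: amine-catalysed condensation of malonic acid at the aryl aldehyde and decarboxylative elimination in pyridine should give only the (E)-cinnamic acid, while the hindered ester and the free phenol do not react and C3 already holds its thermodynamic configuration.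

Step 7
Reactants: 13 (E)-3-[(2R,3R)-2-(3,4-dimethoxyphenyl)-3-(ethoxycarbonyl)-7-hydroxy-2,3-dihydro-1-benzofuran-5-yl]prop-2-enoic acid
Product: 14 (E)-3-[(2R,3S)-2-(3,4-dimethoxyphenyl)-7-hydroxy-3-(hydroxymethyl)-2,3-dihydro-1-benzofuran-5-yl]prop-2-enoic acid
Conditions: LiOMe (2.0 equiv), THF/MeOH, 0 °C; then LiBH4 (4 equiv), 0 °C to rt; then 1 M HCl, 0 °C, to pH 3
Reagents that add atoms: none
Why: Chemoselective ester reduction with lithium borohydride: once the acid and the phenol are held as lithium salts, which borohydride does not reduce, hydride should take only the ethyl ester to the primary alcohol and leave the conjugated alkene, and since no bond at C2 or C3 is broken the change from 3R to 3S is a change of CIP priority only.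

Compound list
1 | 5-iodovanillin (4-hydroxy-3-iodo-5-methoxybenzaldehyde) | COc1cc(C=O)cc(I)c1O | starting material
2 | 3,4-dihydroxy-5-iodobenzaldehyde | O=Cc1cc(O)c(O)c(I)c1 | intermediate
3 | 3,4-dimethoxybenzyl chloride | COc1ccc(CCl)cc1OC | starting material
4 | 4-[(3,4-dimethoxyphenyl)methoxy]-3-hydroxy-5-iodobenzaldehyde (monobenzyl ether) | COc1ccc(COc2c(O)cc(C=O)cc2I)cc1OC | intermediate
5 | 2-[(3,4-dimethoxyphenyl)methoxy]-5-formyl-3-iodophenyl acetate | COc1ccc(COc2c(OC(C)=O)cc(C=O)cc2I)cc1OC | intermediate
6 | ethyl diazoacetate | CCOC(=O)C=[N+]=[N-] | starting material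
7 | ethyl 2-{3-acetoxy-2-[(3,4-dimethoxyphenyl)methoxy]-5-formylphenyl}-2-diazoacetate | CCOC(=O)C(=[N+]=[N-])c1cc(C=O)cc(OC(C)=O)c1OCc1ccc(OC)c(OC)c1 | intermediate
8 | rhodium carbenoid at the later C3 (carboxylate ligands of the catalyst omitted) | CCOC(=O)C(=[Rh])c1cc(C=O)cc(OC(C)=O)c1OCc1ccc(OC)c(OC)c1 | intermediate
9 | ethyl (2R,3S)-7-acetoxy-2-(3,4-dimethoxyphenyl)-5-formyl-2,3-dihydro-1-benzofuran-3-carboxylate (cis) | COc1ccc([C@@H]2Oc3c(OC(C)=O)cc(C=O)cc3[C@@H]2C(=O)OCC)cc1OC | intermediate
10 | ethyl (2R,3R)-2-(3,4-dimethoxyphenyl)-5-formyl-7-hydroxy-2,3-dihydro-1-benzofuran-3-carboxylate (trans) | COc1ccc([C@@H]2Oc3c(O)cc(C=O)cc3[C@H]2C(=O)OCC)cc1OC | intermediate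
11 | malonic acid | OC(=O)CC(=O)O | starting material
12 | 2-{[(2R,3R)-2-(3,4-dimethoxyphenyl)-3-(ethoxycarbonyl)-7-hydroxy-2,3-dihydro-1-benzofuran-5-yl]methylidene}propanedioic acid | COc1ccc([C@@H]2Oc3c(O)cc(C=C(C(=O)O)C(=O)O)cc3[C@H]2C(=O)OCC)cc1OC | intermediate
13 | (E)-3-[(2R,3R)-2-(3,4-dimethoxyphenyl)-3-(ethoxycarbonyl)-7-hydroxy-2,3-dihydro-1-benzofuran-5-yl]prop-2-enoic acid | COc1ccc([C@@H]2Oc3c(O)cc(/C=C/C(=O)O)cc3[C@H]2C(=O)OCC)cc1OC | intermediate
14 | (E)-3-[(2R,3S)-2-(3,4-dimethoxyphenyl)-7-hydroxy-3-(hydroxymethyl)-2,3-dihydro-1-benzofuran-5-yl]prop-2-enoic acid | COc1ccc([C@@H]2Oc3c(O)cc(/C=C/C(=O)O)cc3[C@H]2CO)cc1OC | target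

Total step count: 7. Longest linear sequence: 7 steps (1 to 14).

Steps most likely to fail

Step 4. The acetoxy group next to O1 turns the benzyl ether out of the plane of ring A, and the catalyst may then discriminate less well between the two enantiotopic benzylic hydrogens, so that 9 and everything after it would be of low enantiomeric purity. The fallback gives up catalyst control of the missing selectivity and resolves instead; it sets out from acid 13 of insufficient enantiomeric purity and comes back to 13. Acid 13 would be crystallised from ethanol with 1-phenylethylamine (the enantiomer of the amine to be chosen by trial) as 1-phenylethylammonium (E)-3-[(2R,3R)-2-(3,4-dimethoxyphenyl)-3-(ethoxycarbonyl)-7-hydroxy-2,3-dihydro-1-benzofuran-5-yl]prop-2-enoate F1. The salt would be recrystallised and 13 set free with cold 1 M HCl.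

Step 3. Carbon–carbon bond formation at the iodide flanked by the benzyloxy group may be slow, and palladium-induced loss of N2 from 6 (carbene dimerisation) may take over. The fallback sets out from 5 and comes back to 7 by the classical arylacetate and diazo-transfer sequence. The aldehyde of 5 would be masked with HC(OMe)3 and catalytic pyridinium p-toluenesulfonate in CH2Cl2 as 2-[(3,4-dimethoxyphenyl)methoxy]-5-(dimethoxymethyl)-3-iodophenyl acetate F2. F2 would be coupled with the Reformatsky reagent BrZnCH2CO2Et (Pd(dba)2, P(t-Bu)3, THF, rt) to ethyl 2-{3-acetoxy-2-[(3,4-dimethoxyphenyl)methoxy]-5-(dimethoxymethyl)phenyl}acetate F3. Work-up with dilute aqueous acid would release the aldehyde in ethyl 2-{3-acetoxy-2-[(3,4-dimethoxyphenyl)methoxy]-5-formylphenyl}acetate F4. Regitz diazo transfer to F4 (4-acetamidobenzenesulfonyl azide, DBU, MeCN, 0 °C) would give 7.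

Step 7. The dilithium salt of 13 may separate from the medium so that the ester reduction stalls, or residual acidic protons may turn borohydride into borane, which would attack the carboxyl group or the alkene. The fallback sets out from 10 and comes back at 14 with the order of the last two operations reversed. LiAlH4 (THF, 0 °C) would reduce the ester and the aldehyde of 10 to (2R,3S)-2-(3,4-dimethoxyphenyl)-3,5-bis(hydroxymethyl)-2,3-dihydro-1-benzofuran-7-ol F5. MnO2 (acetone, rt) would reoxidise only the benzylic alcohol on ring A to (2R,3S)-2-(3,4-dimethoxyphenyl)-7-hydroxy-3-(hydroxymethyl)-2,3-dihydro-1-benzofuran-5-carbaldehyde F6. Knoevenagel–Doebner condensation of F6 with malonic acid (pyridine, piperidine, 85 °C) would pass through 2-{[(2R,3S)-2-(3,4-dimethoxyphenyl)-7-hydroxy-3-(hydroxymethyl)-2,3-dihydro-1-benzofuran-5-yl]methylidene}propanedioic acid F7 and give 14.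

Further compounds
F1 | step 4 | 1-phenylethylammonium (E)-3-[(2R,3R)-2-(3,4-dimethoxyphenyl)-3-(ethoxycarbonyl)-7-hydroxy-2,3-dihydro-1-benzofuran-5-yl]prop-2-enoate (one enantiomer of the amine, its stereocentre left unspecified in the SMILES) | COc1ccc([C@@H]2Oc3c(O)cc(/C=C/C(=O)[O-])cc3[C@H]2C(=O)OCC)cc1OC.CC([NH3+])c1ccccc1
F2 | step 3 | 2-[(3,4-dimethoxyphenyl)methoxy]-5-(dimethoxymethyl)-3-iodophenyl acetate | COc1ccc(COc2c(OC(C)=O)cc(C(OC)OC)cc2I)cc1OC
F3 | step 3 | ethyl 2-{3-acetoxy-2-[(3,4-dimethoxyphenyl)methoxy]-5-(dimethoxymethyl)phenyl}acetate | CCOC(=O)Cc1cc(C(OC)OC)cc(OC(C)=O)c1OCc1ccc(OC)c(OC)c1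
F4 | step 3 | ethyl 2-{3-acetoxy-2-[(3,4-dimethoxyphenyl)methoxy]-5-formylphenyl}acetate | CCOC(=O)Cc1cc(C=O)cc(OC(C)=O)c1OCc1ccc(OC)c(OC)c1
F5 | step 7 | (2R,3S)-2-(3,4-dimethoxyphenyl)-3,5-bis(hydroxymethyl)-2,3-dihydro-1-benzofuran-7-ol | COc1ccc([C@@H]2Oc3c(O)cc(CO)cc3[C@H]2CO)cc1OC
F6 | step 7 | (2R,3S)-2-(3,4-dimethoxyphenyl)-7-hydroxy-3-(hydroxymethyl)-2,3-dihydro-1-benzofuran-5-carbaldehyde | COc1ccc([C@@H]2Oc3c(O)cc(C=O)cc3[C@H]2CO)cc1OC
F7 | step 7 | 2-{[(2R,3S)-2-(3,4-dimethoxyphenyl)-7-hydroxy-3-(hydroxymethyl)-2,3-dihydro-1-benzofuran-5-yl]methylidene}propanedioic acid | COc1ccc([C@@H]2Oc3c(O)cc(C=C(C(=O)O)C(=O)O)cc3[C@H]2CO)cc1OC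
A1 | direct plan | methyl (E)-3-(3-amino-4,5-dihydroxyphenyl)prop-2-enoate | COC(=O)/C=C/c1cc(O)c(O)c(N)c1
A2 | direct plan | methyl (E)-3-(5-acetoxy-3-diazo-4-oxocyclohexa-1,5-dien-1-yl)prop-2-enoate | COC(=O)/C=C/C1=CC(=[N+]=[N-])C(=O)C(OC(C)=O)=C1
A3 | direct plan | (E)-3-(3,4-dimethoxyphenyl)prop-2-en-1-yl acetate | COc1ccc(/C=C/COC(C)=O)cc1OC
A4 | direct plan | methyl (E)-3-[(2R,3S)-7-acetoxy-3-(acetoxymethyl)-2-(3,4-dimethoxyphenyl)-2,3-dihydro-1-benzofuran-5-yl]prop-2-enoate | COc1ccc([C@@H]2Oc3c(OC(C)=O)cc(/C=C/C(=O)OC)cc3[C@H]2COC(C)=O)cc1OC
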